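## Retrosynthetic overview
1. Target **18** comes from late α-methylenation of lactone **17**. **17** comes from an epoxide acetolysis/oxa-cyclisation cascade (C8-OAc, 9,12-THF, C13-OH) of trans-bis-epoxide **16**. **16** comes from Shi double epoxidation of the macrocyclic (E,E)-diene **15**.
2. The 14-membered ring is closed at C2–C3 by an intramolecular direct vinylogous aldol of a butenolide γ-carbon onto the C3 aldehyde of **12**. The cis-fused lactone (C1) comes from face-selective 1,4-reduction of the butenolide.
3. **12** comes from Stille coupling (C1–C14) of stannylbutenolide **3** with a farnesol-derived allylic chloride. The C4 methyl stereocentre comes from Ru-BINAP hydrogenation of a tiglic-type acid.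
4. Ring order: butenolide (present from the start), then the 14-membered carbocycle, then the cis-lactone, then the two epoxides, then the THF, then the exocyclic methylene.

Assumption: all-E farnesol is used, and the catalyst enantiomeric series (BINAP, cinchona, fructose ketone) are chosen to give the depicted absolute configurations.

## Route

**Step 1**
Reactants: 1 tetronic acid (furan-2,4(3H,5H)-dione)
Product: 2 4-bromofuran-2(5H)-one
Conditions: (COBr)2, DMF (cat.), CH2Cl2, 0 °C → rt
Reagents that add atoms: oxalyl bromide, O=C(Br)C(=O)Br (supplies Br)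
Why: The tetronic acid enol OH is converted to the vinyl bromide (Vilsmeier-type halogenation); no stereocentre is formed.

**Step 2**
Reactants: 2
Product: 3 4-(tributylstannyl)furan-2(5H)-one
Conditions: (Bu3Sn)2, Pd(PPh3)4 (5 mol%), toluene, 100 °C
Reagents that add atoms: hexabutylditin, CCCC[Sn](CCCC)(CCCC)[Sn](CCCC)(CCCC)CCCC (supplies SnBu3)
Why: Pd-catalysed vinyl bromide stannylation gives the Stille partner.

**Step 3**
Reactants: 4 (2E,6E)-farnesol
Product: 5 farnesyl acetate
Conditions: Ac2O, pyridine, DMAP (cat.), CH2Cl2, 0 °C → rt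
Reagents that add atoms: acetic anhydride, CC(=O)OC(C)=O
Why: Acetylation protects the allylic alcohol so the later SeO2 oxidation is selective.

**Step 4**
Reactants: 5
Product: 6 (2E,6E,10E)-12-acetoxy-2,6,10-trimethyldodeca-2,6,10-trienal
Conditions: SeO2 (10 mol%), TBHP, CH2Cl2, 0 °C → rt; then MnO2, rt (one pot)
Reagents that add atoms: tert-butyl hydroperoxide, CC(C)(C)OO (oxygen source)
Why: Riley/Sharpless allylic oxidation occurs at the terminal E-methyl, and MnO2 takes the allylic alcohol on to the E-enal.

**Step 5**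
Reactants: 6
Product: 7 (2E,6E,10E)-12-acetoxy-2,6,10-trimethyldodeca-2,6,10-trienoic acid
Conditions: NaClO2, NaH2PO4, 2-methyl-2-butene, tBuOH/H2O, rt
Reagents that add atoms: sodium chlorite, [Na+].[O-]Cl=O (oxygen source)
Why: Pinnick oxidation converts the aldehyde to the acid without touching the trisubstituted alkenes.

**Step 6**
Reactants: 7
Product: 8 (2S,6E,10E)-12-acetoxy-2,6,10-trimethyldodeca-6,10-dienoic acid
Conditions: H2 (100 atm), Ru(OAc)2[(S)-BINAP] (0.5 mol%), MeOH, 25 °C
Reagents that add atoms: none
Why: Carboxylate-directed Ru-BINAP asymmetric hydrogenation of a tiglic-type (α-methyl) enoic acid sets the first stereocentre, C4 (S), and leaves the isolated trisubstituted alkenes untouched.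

**Step 7**
Reactants: 8
Product: 9 (2S,6E,10E)-2,6,10-trimethyldodeca-6,10-diene-1,12-diol
Conditions: LiAlH4, THF, 0 °C → rt
Reagents that add atoms: none
Why: LiAlH4 reduces the acid to the primary alcohol and cleaves the acetate in one operation; C4 is not epimerisable (no adjacent carbonyl after reduction).

**Step 8**
Reactants: 9
Product: 10 (2S,6E,10E)-12-chloro-2,6,10-trimethyldodeca-6,10-dien-1-ol
Conditions: NCS, Me2S, CH2Cl2, −20 → 0 °C
Reagents that add atoms: N-chlorosuccinimide, O=C1CCC(=O)N1Cl (supplies Cl)
Why: Corey–Kim chlorination is selective for the allylic alcohol over the saturated primary alcohol, with no allylic transposition.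

**Step 9**
Reactants: 10; 3 4-(tributylstannyl)furan-2(5H)-one
Product: 11 4-[(2E,6E,11S)-12-hydroxy-3,7,11-trimethyldodeca-2,6-dien-1-yl]furan-2(5H)-one
Conditions: Pd2(dba)3 (2.5 mol%), AsPh3 (20 mol%), LiCl, DMF, 45 °C
Reagents that add atoms: none
Why: Stille coupling of an allylic chloride with a vinylstannane occurs at the primary (α) carbon with retention of alkene geometry, forming the C1–C14 bond.

**Step 10**
Reactants: 11
Product: 12 4-[(2E,6E,11S)-3,7,11-trimethyl-12-oxododeca-2,6-dien-1-yl]furan-2(5H)-one
Conditions: TEMPO (5 mol%), PhI(OAc)2, CH2Cl2, rt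
Reagents that add atoms: none
Why: TEMPO/BAIB oxidises the primary alcohol under mild, non-basic conditions, so the α-stereocentre (C4) is not epimerised.

**Step 11**
Reactants: 12
Product: 13 (2R,3R,4S,8E,12E)-3-hydroxycembra-1(15),8,12-trien-16,2-olide (macrocyclic butenolide)
Conditions: quinine-derived squaramide (20 mol%), CH2Cl2 (0.002 M), 4 Å MS, syringe-pump addition over 24 h, 20 °C
Reagents that add atoms: none
Why: Proposed new method: the tertiary amine deprotonates the butenolide γ-CH2 to an ion-paired 2-oxidofuran while the squaramide NH groups bind and orient the C3 aldehyde, so an intramolecular direct vinylogous aldol closes the 14-membered ring at C2–C3 through the γ-carbon. The catalyst and the C4 methyl stereocentre favour the 2,3-syn (threo) adduct that sets C2 (R) and C3 (R). The closest known reaction type is the intermolecular organocatalytic direct vinylogous aldol of butenolides (and the Mukaiyama vinylogous aldol of 2-silyloxyfurans), which has not been applied to macrocyclisation.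

**Step 12**
Reactants: 13
Product: 14 (1S,2R,3R,4S,8E,12E)-3-hydroxycembra-8,12-dien-16,2-olide (cis-fused lactone)
Conditions: L-Selectride (3 equiv), THF, −78 °C; then aq. NH4Cl
Reagents that add atoms: none
Why: Conjugate reduction delivers hydride to C1 from the peripheral face anti to the C3 side chain, because the macrocyclic tether covers the other face. This pushes C14 cis to C3 and sets C1 (S) with the cis ring fusion, and the isolated alkenes survive.

**Step 13**
Reactants: 14
Product: 15 (1S,2R,3R,4S,8E,12E)-3-acetoxycembra-8,12-dien-16,2-olide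
Conditions: Ac2O, pyridine, DMAP (cat.), CH2Cl2, 0 °C → rt
Reagents that add atoms: acetic anhydride, CC(=O)OC(C)=O
Why: Acetylation is done on the saturated lactone, where the γ-position is no longer acidic and E1cB loss of the C3 acetate cannot occur.

**Step 14**
Reactants: 15
Product: 16 (1S,2R,3R,4S,8R,9R,12R,13R)-3-acetoxy-8,9:12,13-diepoxycembran-16,2-olide
Conditions: Shi D-fructose-derived ketone (0.6 equiv), Oxone, K2CO3, Bu4NHSO4, Na2B4O7/EDTA, MeCN/DMM, 0 °C, pH 10.5
Reagents that add atoms: Oxone (KHSO5), OOS(=O)(=O)[O-].[K+] (supplies the two epoxide oxygens)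
Why: Shi asymmetric epoxidation through the chiral dioxirane spiro transition state adds oxygen to both E-trisubstituted alkenes from the same enantioface, giving the 8,9- and 12,13-trans-epoxides that set the C8, C9, C12 and C13 configurations under reagent control.

**Step 15**
Reactants: 16
Product: 17 (1S,2R,3R,4S,8S,9R,12S,13R)-3,8-diacetoxy-13-hydroxy-9,12-epoxycembran-16,2-olide
Conditions: AcOH/CH2Cl2 (1:1), CSA (5 mol%), 30 °C
Reagents that add atoms: acetic acid, CC(=O)O (supplies the C8 acetoxy group)
Why: Acid-promoted acetolysis of the 8,9-epoxide occurs at tertiary C8 with inversion, leaving the C9 oxygen with retention as a free hydroxyl. That hydroxyl then opens the 12,13-epoxide at tertiary C12 in a 5-exo, inversion step, giving the 2,5-cis THF and the C13 alcohol (tandem epoxide-opening cascade).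

**Step 16**
Reactants: 17
Product: 18 target, (1S,2R,3R,4S,8S,9R,12S,13R)-3,8-diacetoxy-13-hydroxy-9,12-epoxycembran-15(17)-en-16,2-olide
Conditions: LiHMDS (2.6 equiv), THF, −78 °C; then CH2=NMe2+ I− (3 equiv), −78 → 0 °C; then MeI; then aq. NaHCO3, rt
Reagents that add atoms: Eschenmoser's salt, C=[N+](C)C.[I-] (supplies the exocyclic CH2)
Why: Lactone enolate aminomethylation followed by quaternisation and elimination (Eschenmoser α-methylenation) installs C15=C17; the extra base equivalent covers the free C13-OH, and no existing stereocentre is enolisable.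

## Compound list
1 | tetronic acid | O=C1CC(=O)CO1 | starting material
2 | 4-bromofuran-2(5H)-one | O=C1C=C(Br)CO1 | intermediate
3 | 4-(tributylstannyl)furan-2(5H)-one | O=C1C=C([Sn](CCCC)(CCCC)CCCC)CO1 | intermediate
4 | (2E,6E)-farnesol | OC/C=C(C)/CC/C=C(C)/CCC=C(C)C | starting material
5 | farnesyl acetate | CC(=O)OC/C=C(C)/CC/C=C(C)/CCC=C(C)C | intermediate
6 | (2E,6E,10E)-12-acetoxy-2,6,10-trimethyldodeca-2,6,10-trienal | CC(=O)OC/C=C(C)/CC/C=C(C)/CC/C=C(C)/C=O | intermediate
7 | (2E,6E,10E)-12-acetoxy-2,6,10-trimethyldodeca-2,6,10-trienoic acid | CC(=O)OC/C=C(C)/CC/C=C(C)/CC/C=C(C)/C(=O)O | intermediate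
8 | (2S,6E,10E)-12-acetoxy-2,6,10-trimethyldodeca-6,10-dienoic acid | CC(=O)OC/C=C(C)/CC/C=C(C)/CCC[C@H](C)C(=O)O | intermediate
9 | (2S,6E,10E)-2,6,10-trimethyldodeca-6,10-diene-1,12-diol | OC/C=C(C)/CC/C=C(C)/CCC[C@H](C)CO | intermediate
10 | (2S,6E,10E)-12-chloro-2,6,10-trimethyldodeca-6,10-dien-1-ol | ClC/C=C(C)/CC/C=C(C)/CCC[C@H](C)CO | intermediate
11 | 4-[(2E,6E,11S)-12-hydroxy-3,7,11-trimethyldodeca-2,6-dien-1-yl]furan-2(5H)-one | O=C1C=C(C/C=C(C)/CC/C=C(C)/CCC[C@H](C)CO)CO1 | intermediate
12 | 4-[(2E,6E,11S)-3,7,11-trimethyl-12-oxododeca-2,6-dien-1-yl]furan-2(5H)-one | O=C1C=C(C/C=C(C)/CC/C=C(C)/CCC[C@H](C)C=O)CO1 | intermediate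
13 | (2R,3R,4S,8E,12E)-3-hydroxycembra-1(15),8,12-trien-16,2-olide | C=1C(=O)O[C@H]2[C@H](O)[C@@H](C)CCC/C(C)=C/CC/C(C)=C/CC12 | intermediate
14 | (1S,2R,3R,4S,8E,12E)-3-hydroxycembra-8,12-dien-16,2-olide | C1C(=O)O[C@H]2[C@H](O)[C@@H](C)CCC/C(C)=C/CC/C(C)=C/C[C@@H]12 | intermediate
15 | (1S,2R,3R,4S,8E,12E)-3-acetoxycembra-8,12-dien-16,2-olide | C1C(=O)O[C@H]2[C@H](OC(C)=O)[C@@H](C)CCC/C(C)=C/CC/C(C)=C/C[C@@H]12 | intermediate
16 | (1S,2R,3R,4S,8R,9R,12R,13R)-3-acetoxy-8,9:12,13-diepoxycembran-16,2-olide | C1C(=O)O[C@H]2[C@H](OC(C)=O)[C@@H](C)CCC[C@@]3(C)O[C@@H]3CC[C@@]4(C)O[C@@H]4C[C@@H]12 | intermediate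
17 | (1S,2R,3R,4S,8S,9R,12S,13R)-3,8-diacetoxy-13-hydroxy-9,12-epoxycembran-16,2-olide | C1C(=O)O[C@H]2[C@H](OC(C)=O)[C@@H](C)CCC[C@](C)(OC(C)=O)[C@H]3CC[C@](C)(O3)[C@H](O)C[C@@H]12 | intermediate
18 | target (CID10479028) | C=C1C(=O)O[C@H]2[C@H](OC(C)=O)[C@@H](C)CCC[C@](C)(OC(C)=O)[C@H]3CC[C@](C)(O3)[C@H](O)C[C@@H]12 | target

## Totals
- Total steps: 16 (two-step stannane branch plus the 14-step farnesol line).
- Longest linear sequence: 14 steps (farnesol 4 → 18).

## Three steps most likely to fail
1. **Step 11 (proposed new macrocyclic vinylogous aldol).** Oligomerisation, C4 epimerisation or the wrong C2/C3 diastereomer are the main risks.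
   - Fallback (known chemistry): close the ring by intramolecular Nozaki–Hiyama–Kishi allylation instead. Use a Baylis–Hillman-derived 2-(bromomethyl)alk-2-enoate and a C2 aldehyde (CrCl2/NiCl2), forming C1–C2 and the lactone in one step. If the trans-lactone results, invert C2 by Mitsunobu lactonisation of the hydroxy-acid.
2. **Step 15 (acetolysis/oxa-cyclisation cascade).** Loss of inversion at tertiary C8 or competing C12 opening by acetate are the main risks.
   - Fallback: go stepwise. Use CSA in MeCN/H2O for the hydrolytic opening and 5-exo cyclisation to the C8 tertiary alcohol and THF. Then protect C13-OH (TESOTf), acetylate C8 (Ac2O, Sc(OTf)3) and remove the silyl group (HF·py).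
3. **Step 12 (cis-selective 1,4-reduction).** Hydride may attack the wrong face, or γ-deprotonation may compete.
   - Fallback: keep the butenolide through the acetylation, Shi and cascade steps and hydrogenate it afterwards (H2, Rh/Al2O3). The rigid THF-bridged polycycle then has only one alkene left and a hindered concave face, which should favour the cis ring fusion.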